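## Structural features

The target is a 1,7-diarylheptanoid in which the oxygens on C1 and C5 of the heptane chain are one atom, so the core is a tetrahydropyran (O1, C2–C6). C2 carries a 4-hydroxy-3-methoxyphenyl group directly, C4 a free secondary hydroxyl, and C6 a 2-(4-hydroxy-3-methoxyphenyl)ethyl chain. The stereocentres C2 (S), C4 (R) and C6 (S) are not adjacent but stand in a 1,3,5-relationship, separated by C3, C5 and O1. All three substituents lie on one face, so all are equatorial in the chair, the thermodynamically preferred arrangement. The two arenes are identical guaiacyl units, so one protecting group and one family of building blocks serve both ends. The fragile points are the C2–O1 bond and the phenols. C2–O1 is a benzylic ether para to an oxygen donor, so it can ionise under acid, open by retro-oxa-Michael reaction whenever C4 is a ketone, and undergo hydrogenolysis. The free phenols are oxidisable and would consume titanium Lewis acids and acylating agents. The real difficulty is absolute control at C6, an unactivated ether carbon far from any directing group, and installation of C2 without relying on kinetic control at a configurationally labile centre. The key step uses the fact that C3–C4–C5 with the C4 oxygen is an acetoacetate unit flanked by C2 and C6, both at the oxidation level of aldehyde carbons, with O1 being the aldol oxygen of C6 that can add back to C2 in a conjugate sense.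

## Logic of the disconnections

14 to 13. The two phenolic O–H bonds are traced back to O–CH2Ph bonds. The skeleton is unchanged; the gain is that every earlier intermediate is free of acidic, oxidisable phenols and tolerates titanium Lewis acids, an acylating C4 donor and hydride. The forward step must cleave two aryl benzyl ethers while sparing the benzylic C2–O1 bond of the ring.

13 to 12. The C4–H bond is removed and C4 returns to a ketone. One stereocentre disappears and the ring acquires the carbonyl that matches a 1,3-dicarbonyl synthon. The forward step must deliver hydride along the axial direction of the chair so that the hydroxyl comes out equatorial, cis to the groups on C2 and C6.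

12 to 10 (through 11). A C3–CO2iPr bond is added back. The ester makes C3 doubly activated, which is what allows C2–C3 to be formed by condensation with an aldehyde. The price is one forward step that must remove the ester without scrambling C2 relative to C6.

10 to 5 + 6 + 7 (through 9 and 8). Three bonds are cut: O1–C2, C2–C3 and C5–C6. The ring, both ring stereocentres and the whole carbon skeleton fall apart into two aldehydes and a four-carbon acetoacetyl donor; this is the largest simplification in the plan. Forward, C5–C6 must be made first and enantioselectively on 5, 7 must enter only afterwards, and the closure O1–C2 must be reversible so that C2 settles cis to C6.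

5 to 4 to 2 (through 3) to 1. The aldehyde is taken back to the primary alcohol 4, the terminal C–O bond of 4 to the C=C bond of 2, and the O–benzyl bond of 2 to the phenol of 1. This ties the aliphatic aldehyde to a cheap allylphenol with the arene substitution already in place. The forward demands are anti-Markovnikov hydration, an oxidation that stops at the aldehyde, and O-alkylation without allyl migration.

6 and 7 are not disconnected further. Both are bought, 7 being a stock compound that already carries the benzyl group it shares with 5.

## Other disconnections considered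

Alternative 1: The cut is at C3–C4 and C4–C5, with C4 as the acyl-anion carbon of a dithiane.
- Forward key step: the lithio derivative of tert-butyl(1,3-dithian-2-yl)dimethylsilane A2 would open the alkyl epoxide (S)-2-{2-[4-(benzyloxy)-3-methoxyphenyl]ethyl}oxirane A3 at its CH2. A polar cosolvent would then trigger 1,4-Brook migration of silicon to the new alkoxide, and the regenerated dithiane anion would open the aryl epoxide (R)-2-[4-(benzyloxy)-3-methoxyphenyl]oxirane A4. The product is the open-chain dithiane A1, with C4 masked as a ketone, the C6 oxygen silylated and the C2 oxygen free.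
- In its favour: both oxygen-bearing centres come from reagent-defined epoxides, three components are joined in one flask, and the C4 carbonyl arrives protected.
- Against it here: no ring is formed. Since A1 holds both oxygens, ring closure must expel one of them, most plausibly by acid-promoted ionisation at the p-alkoxybenzylic C2. That erases the configuration bought with A4 and leaves C2 to thermodynamic control anyway. A4 is an acid-labile p-alkoxystyrene oxide, prone to rearrangement and to attack at the benzylic carbon. Dithiane removal needs oxidants or thiophilic metal salts in the presence of two electron-rich arenes.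
- Comparison: in one-flask three-component convergence it is the equal of the chosen plan. In modularity and independence from the ring's thermodynamic preference it is the better, since a C6 epimer would need only the other enantiomer of A3. In structure it delivers a chain where the chosen plan delivers the ring. In mechanism it uses strongly basic organolithium relay chemistry where the chosen plan uses a Lewis-acid cascade. In step economy it is clearly longer: two enantioenriched epoxides, coupling, desilylation and cyclisation, dethioketalisation, then the same reduction and debenzylation.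

Alternative 2: The cut is at C5–C6 of the ring and at C7–C8 of the side chain (the two carbons between C6 and the distal arene).
- Forward key step: a Lewis acid would activate aldehyde 7, and the enol-ether carbon of vinyl ether A6 would add to it in a Mukaiyama-type aldol step. The oxocarbenium ion generated at C6 would then be trapped by the tethered allylsilane in a Prins closure, giving the 4-methylidene tetrahydropyran A5.
- In its favour: two C–C bonds and the ring form in one step, and the chair-like Prins transition state gives 2,6-cis kinetically.
- Against it here: C2 must be installed beforehand as a benzylic ether stereocentre in A6 and carried through oxocarbenium chemistry, where oxonia-Cope rearrangement and benzylic ionisation are the known racemisation channels. This is why the ring arene of A6 and A5 carries an acyl group, and it means two different phenol protecting groups. A5 also carries a superfluous C8 hydroxyl that must be removed next to the sensitive C2–O1 bond, and C4 arrives as C=CH2, which must be cleaved oxidatively in the presence of electron-rich arenes.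
- Comparison: in ring stereocontrol it is the equal of the chosen plan, and in not needing an equilibrium it is the better. In the number of external chiral reagents (one) it is the equal. In structure its key product is further from the target (wrong C4 function, extra C8 oxygen) where the chosen plan gives the correct C4 oxidation level. In mechanism both are Lewis-acid cascades, closing by C–C bond formation in the alternative and by C–O bond formation in the chosen plan. In step economy it is worse: deoxygenation, alkene cleavage, reduction and two deprotections follow the key step, against three steps in the chosen plan.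

Alternative 3: The cut is at C2–C3 and O1–C6.
- Forward key step: the terminal CH2 of the bis(silyl enol ether) A8, made from diketone A9, would add to aldehyde 7 under a chiral titanium–BINOL Lewis acid in a vinylogous Mukaiyama aldol. Acid would then condense the new hydroxyl with the distal carbonyl to give dihydropyranone A7, whose only stereocentre is C2.
- In its favour: the chiral controller is catalytic, which is better than the stoichiometric titanium complex of the chosen plan. No activating ester has to be removed, also better. One hydrogenation could in principle saturate C5=C6 and remove both benzyl groups before borohydride reduction, so two steps could follow the key step against three, again better.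
- Against it here: the enantio-determining addition is to the poorly electrophilic, electron-rich aldehyde 7. The centre it creates is the labile benzylic C2, which in A7 is β to the enone carbonyl. Acidic cyclodehydration or later acid or base can therefore racemise it by ring opening, with no second centre to correct it. C6 would then depend on substrate-controlled hydrogenation of a trisubstituted enol-ether double bond under conditions that also threaten C2–O1.
- Comparison: overall step count is about equal, because A9 and A8 must be prepared. In structure and mechanism the plans are mirror images: the chosen plan anchors the absolute configuration at the robust C6 and lets the labile C2 follow by equilibrium, whereas alternative 3 anchors it at C2 and relies on relay to C6.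

Key step: step 4

Assumption: the sense of induction in step 4 is taken to be ligand-controlled. The tert-leucinol-derived Schiff base is used as the enantiomer that leads to the 5S alcohol 8; its antipode is equally accessible should the opposite sense be required.

## Route

Step 1
Reactants: 1 eugenol (2-methoxy-4-(prop-2-en-1-yl)phenol)
Product: 2 1-(benzyloxy)-2-methoxy-4-(prop-2-en-1-yl)benzene
Conditions: BnBr, K2CO3, acetone, reflux
Reagents that add atoms: benzyl bromide, BrCc1ccccc1
Why: Williamson ether synthesis; the phenoxide formed by K2CO3 displaces bromide by SN2, and the base is too weak to move the allyl double bond into conjugation.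

Step 2
Reactants: 2 1-(benzyloxy)-2-methoxy-4-(prop-2-en-1-yl)benzene
Product: 4 3-[4-(benzyloxy)-3-methoxyphenyl]propan-1-ol, via alkylborane 3 (not isolated)
Conditions: 9-BBN, THF, 0 °C to rt; then NaOH (aq), H2O2, 0 °C to rt
Reagents that add atoms: hydrogen peroxide, OO; 9-borabicyclo[3.3.1]nonane, B1C2CCCC1CCC2 (retained only in intermediate 3)
Why: Hydroboration–oxidation; the bulky borane places boron on the terminal alkene carbon (anti-Markovnikov) and alkaline peroxide replaces boron by hydroxyl, while the aryl ethers are inert.

Step 3
Reactants: 4 3-[4-(benzyloxy)-3-methoxyphenyl]propan-1-ol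
Product: 5 3-[4-(benzyloxy)-3-methoxyphenyl]propanal
Conditions: Dess–Martin periodinane, CH2Cl2, 0 °C to rt
Reagents that add atoms: none
Why: Dess–Martin oxidation (ligand exchange at hypervalent iodine, then α-hydrogen removal) stops at the aldehyde under near-neutral anhydrous conditions and leaves the electron-rich arene alone; 5 is used at once to limit self-aldol loss.

Step 4
Reactants: 5 3-[4-(benzyloxy)-3-methoxyphenyl]propanal; 6 diketene (4-methylideneoxetan-2-one); 7 4-(benzyloxy)-3-methoxybenzaldehyde
Product: 10 isopropyl (2R,6S)-2-[4-(benzyloxy)-3-methoxyphenyl]-6-{2-[4-(benzyloxy)-3-methoxyphenyl]ethyl}-4-hydroxy-5,6-dihydro-2H-pyran-3-carboxylate (enol form of the 2,6-cis 4-oxo ester), via aldol adduct 8 (not isolated), via Knoevenagel adduct 9 (not isolated)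
Conditions: 5, Ti(OiPr)4 (1 equiv), Schiff base of 3,5-di-tert-butylsalicylaldehyde and tert-leucinol (1 equiv), CH2Cl2, −20 °C, slow addition of 6; then 7, TiCl4, −78 to −20 °C
Reagents that add atoms: titanium tetraisopropoxide, CC(C)O[Ti](OC(C)C)(OC(C)C)OC(C)C
Why: Ti(OiPr)4 opens diketene 6 at the acyl carbon to a titanium dienolate of isopropyl acetoacetate, which sits in the chiral tridentate salicylaldimine complex of tetravalent titanium and adds through its terminal carbon to one enantioface of aldehyde 5 (C5–C6; a vinylogous aldol addition, the closest known type being the enantioselective addition of diketene to aldehydes mediated by a titanium Schiff-base complex), so that C6 is set by the ligand as S in 8. TiCl4 then turns the β-keto ester into a chlorotitanium enolate and activates aldehyde 7, and Knoevenagel condensation forms C2–C3 in 9. The C6 oxygen closes the only new ring by 6-endo-trig oxa-Michael addition to the arylidene carbon (O1–C2). This closure is reversible, the electron-rich arene making retro-addition easy, and it drains into the chair in which aryl and arylethyl are both equatorial, so C2 is set under thermodynamic control relative to C6 as the 2,6-cis isomer, while the C6–O bond is never broken and the ligand-derived configuration is kept. The step needs three selectivities: the aliphatic aldehyde must be the aldol acceptor and the aromatic one the Knoevenagel partner, which the order of addition and the lower electrophilicity of 7 secure; the dienolate must react at its γ-carbon, which is inherent to the diketene-derived titanium species; and the benzyl ethers must outlast TiCl4, which the low temperature secures. C3 needs no control because 10 rests as the hydrogen-bonded enol and the ester is removed in step 5.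

Step 5
Reactants: 10 isopropyl (2R,6S)-2-[4-(benzyloxy)-3-methoxyphenyl]-6-{2-[4-(benzyloxy)-3-methoxyphenyl]ethyl}-4-hydroxy-5,6-dihydro-2H-pyran-3-carboxylate
Product: 12 (2S,6S)-2-[4-(benzyloxy)-3-methoxyphenyl]-6-{2-[4-(benzyloxy)-3-methoxyphenyl]ethyl}tetrahydro-4H-pyran-4-one, via keto acid 11 (not isolated)
Conditions: DMF–H2O, microwave, 160 °C
Reagents that add atoms: none
Why: Thermal dealkoxycarbonylation of a β-keto ester; water cleaves the ester (directly or through the acyl ketene formed by loss of isopropanol) and keto acid 11 loses CO2 through the usual cyclic transition state. Any C2 epimerisation by retro-oxa-Michael and re-addition returns the diequatorial 2,6-cis ketone. The change of the C2 descriptor from R to S reflects only the lower CIP rank of C3 once the ester is gone.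

Step 6
Reactants: 12 (2S,6S)-2-[4-(benzyloxy)-3-methoxyphenyl]-6-{2-[4-(benzyloxy)-3-methoxyphenyl]ethyl}tetrahydro-4H-pyran-4-one
Product: 13 (2S,4R,6S)-2-[4-(benzyloxy)-3-methoxyphenyl]-6-{2-[4-(benzyloxy)-3-methoxyphenyl]ethyl}tetrahydro-2H-pyran-4-ol
Conditions: NaBH4, MeOH–THF, −20 to 0 °C
Reagents that add atoms: none
Why: Borohydride reduction of a conformationally fixed six-membered ketone; the small hydride attacks the chair, locked by two equatorial substituents, along the axial trajectory, which should give the equatorial C4 alcohol cis to both substituents (4R). The benzyl ethers are untouched.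

Step 7
Reactants: 13 (2S,4R,6S)-2-[4-(benzyloxy)-3-methoxyphenyl]-6-{2-[4-(benzyloxy)-3-methoxyphenyl]ethyl}tetrahydro-2H-pyran-4-ol
Product: 14 (2S,4R,6S)-2-(4-hydroxy-3-methoxyphenyl)-6-[2-(4-hydroxy-3-methoxyphenyl)ethyl]tetrahydro-2H-pyran-4-ol (target)
Conditions: H2 (1 atm), Pd/C, EtOAc, rt, stopped at full debenzylation
Reagents that add atoms: none
Why: Catalytic hydrogenolysis; aryl benzyl ethers are cleaved much faster than the secondary cyclic benzylic C2–O1 bond under neutral aprotic conditions, and no stereocentre is touched.

## Compound list

1 | eugenol, 2-methoxy-4-(prop-2-en-1-yl)phenol | COc1cc(CC=C)ccc1O | starting material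
2 | 1-(benzyloxy)-2-methoxy-4-(prop-2-en-1-yl)benzene | COc1cc(CC=C)ccc1OCc1ccccc1 | intermediate
3 | 9-{3-[4-(benzyloxy)-3-methoxyphenyl]propyl}-9-borabicyclo[3.3.1]nonane (formed in the flask, not isolated) | COc1cc(CCCB2C3CCCC2CCC3)ccc1OCc1ccccc1 | intermediate
4 | 3-[4-(benzyloxy)-3-methoxyphenyl]propan-1-ol | COc1cc(CCCO)ccc1OCc1ccccc1 | intermediate
5 | 3-[4-(benzyloxy)-3-methoxyphenyl]propanal | COc1cc(CCC=O)ccc1OCc1ccccc1 | intermediate
6 | diketene, 4-methylideneoxetan-2-one | C=C1CC(=O)O1 | starting material
7 | 4-(benzyloxy)-3-methoxybenzaldehyde | COc1cc(C=O)ccc1OCc1ccccc1 | starting material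
8 | isopropyl (5S)-7-[4-(benzyloxy)-3-methoxyphenyl]-5-hydroxy-3-oxoheptanoate (present as its titanium alkoxide, not isolated) | CC(C)OC(=O)CC(=O)C[C@@H](O)CCc1ccc(OCc2ccccc2)c(OC)c1 | intermediate
9 | isopropyl (5S)-2-[4-(benzyloxy)-3-methoxybenzylidene]-7-[4-(benzyloxy)-3-methoxyphenyl]-5-hydroxy-3-oxoheptanoate (alkene geometry not defined, not isolated) | CC(C)OC(=O)C(=Cc1ccc(OCc2ccccc2)c(OC)c1)C(=O)C[C@@H](O)CCc1ccc(OCc2ccccc2)c(OC)c1 | intermediate
10 | isopropyl (2R,6S)-2-[4-(benzyloxy)-3-methoxyphenyl]-6-{2-[4-(benzyloxy)-3-methoxyphenyl]ethyl}-4-hydroxy-5,6-dihydro-2H-pyran-3-carboxylate | COc1cc(CC[C@H]2CC(O)=C(C(=O)OC(C)C)[C@@H](c3ccc(OCc4ccccc4)c(OC)c3)O2)ccc1OCc1ccccc1 | intermediate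
11 | (2R,6S)-2-[4-(benzyloxy)-3-methoxyphenyl]-6-{2-[4-(benzyloxy)-3-methoxyphenyl]ethyl}-4-hydroxy-5,6-dihydro-2H-pyran-3-carboxylic acid (enol form of the keto acid, not isolated) | COc1cc(CC[C@H]2CC(O)=C(C(O)=O)[C@@H](c3ccc(OCc4ccccc4)c(OC)c3)O2)ccc1OCc1ccccc1 | intermediate
12 | (2S,6S)-2-[4-(benzyloxy)-3-methoxyphenyl]-6-{2-[4-(benzyloxy)-3-methoxyphenyl]ethyl}tetrahydro-4H-pyran-4-one | COc1cc(CC[C@H]2CC(=O)C[C@@H](c3ccc(OCc4ccccc4)c(OC)c3)O2)ccc1OCc1ccccc1 | intermediate
13 | (2S,4R,6S)-2-[4-(benzyloxy)-3-methoxyphenyl]-6-{2-[4-(benzyloxy)-3-methoxyphenyl]ethyl}tetrahydro-2H-pyran-4-ol | COc1cc(CC[C@H]2C[C@@H](O)C[C@@H](c3ccc(OCc4ccccc4)c(OC)c3)O2)ccc1OCc1ccccc1 | intermediate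
14 | (2S,4R,6S)-2-(4-hydroxy-3-methoxyphenyl)-6-[2-(4-hydroxy-3-methoxyphenyl)ethyl]tetrahydro-2H-pyran-4-ol | COc1cc(CC[C@H]2C[C@@H](O)C[C@@H](c3ccc(O)c(OC)c3)O2)ccc1O | target

## Step count and least certain steps

Total steps: 7. Longest linear sequence: 7 (1 to 14); 6 and 7 enter at step 4.

Step 4 (key step). The likeliest failures are three:
- insufficient enantioface discrimination on a flexible aliphatic aldehyde, worsened by background addition through ligand-free titanium species;
- a stalled Knoevenagel stage, because 7 is a weak electrophile, so that uncyclised material and acetoacetate-derived condensation by-products accumulate;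
- Lewis-acid-assisted loss of a benzyl group on a chelating guaiacyl ring.

Fallback, from 5, rejoining at 8 and then 10: the C6 centre is made by asymmetric hydrogenation instead of aldol addition. Homologation of 5 with ethyl diazoacetate and catalytic SnCl2 (Roskamp reaction) would give ethyl 5-[4-(benzyloxy)-3-methoxyphenyl]-3-oxopentanoate F1. Hydrogenation over RuCl2[(S)-BINAP] in ethanol would give ethyl (3S)-5-[4-(benzyloxy)-3-methoxyphenyl]-3-hydroxypentanoate F2; the 3S sense is expected by analogy with simple 3-oxoalkanoates, and benzyl ethers are inert to this catalyst. Crossed Claisen condensation of F2 with excess lithium enolate of isopropyl acetate (LiN(iPr)2, THF, −78 to −30 °C) would give 8, now isolated. 8 would then be cyclised with 7 in a separate flask (TiCl4 or BF3·OEt2, CH2Cl2, low temperature) to 10.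

Step 5. The likeliest failures are incomplete cleavage of the hindered secondary ester, and erosion of stereochemical purity at 160 °C by successive retro-oxa-Michael openings at C2–O1 and C6–O1.

Fallback, from 5, rejoining at 12: the ester is changed to methyl so that it can be removed by SN2 dealkylation at lower temperature. Vinylogous Mukaiyama aldol addition of 1-methoxy-1,3-bis(trimethylsilyloxy)buta-1,3-diene to 5 under catalytic Ti(OiPr)4/BINOL (the BINOL enantiomer leading to the 5S alcohol), followed by acidic desilylation, would give methyl (5S)-7-[4-(benzyloxy)-3-methoxyphenyl]-5-hydroxy-3-oxoheptanoate F3. Cyclisation with 7 under TiCl4 would give methyl (2R,6S)-2-[4-(benzyloxy)-3-methoxyphenyl]-6-{2-[4-(benzyloxy)-3-methoxyphenyl]ethyl}-4-hydroxy-5,6-dihydro-2H-pyran-3-carboxylate F4. Krapcho dealkoxycarbonylation (LiCl, wet DMSO, about 120 °C) would give 12.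

Step 6. The likeliest failure is imperfect facial selectivity, with hydride entering equatorially and giving the axial C4 epimer.

Fallback, from 12, rejoining at 13: the alcohol is set by SN2 inversion instead of direct reduction. Reduction with the bulky LiBH(s-Bu)3 (THF, −78 °C) would deliberately give the axial alcohol (2S,4S,6S)-2-[4-(benzyloxy)-3-methoxyphenyl]-6-{2-[4-(benzyloxy)-3-methoxyphenyl]ethyl}tetrahydro-2H-pyran-4-ol F5. Mitsunobu reaction (4-nitrobenzoic acid, PPh3, DIAD) would invert C4 to the equatorial ester (2S,4R,6S)-2-[4-(benzyloxy)-3-methoxyphenyl]-6-{2-[4-(benzyloxy)-3-methoxyphenyl]ethyl}tetrahydro-2H-pyran-4-yl 4-nitrobenzoate F6. Methanolysis (K2CO3, MeOH) would give 13.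

Step 7. The likeliest failure is over-reduction: once the benzyl groups are gone, the p-hydroxybenzylic C2–O1 bond may be opened by hydrogenolysis.

Fallback, from 13, rejoining at 14: debenzylation without hydrogen, by Lewis-acid dealkylation with a cation scavenger (BCl3, pentamethylbenzene, CH2Cl2, −78 °C). This makes no new compound (F0).

## Further compounds

F1 | step 4 | ethyl 5-[4-(benzyloxy)-3-methoxyphenyl]-3-oxopentanoate | CCOC(=O)CC(=O)CCc1ccc(OCc2ccccc2)c(OC)c1
F2 | step 4 | ethyl (3S)-5-[4-(benzyloxy)-3-methoxyphenyl]-3-hydroxypentanoate | CCOC(=O)C[C@@H](O)CCc1ccc(OCc2ccccc2)c(OC)c1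
F3 | step 5 | methyl (5S)-7-[4-(benzyloxy)-3-methoxyphenyl]-5-hydroxy-3-oxoheptanoate | COC(=O)CC(=O)C[C@@H](O)CCc1ccc(OCc2ccccc2)c(OC)c1
F4 | step 5 | methyl (2R,6S)-2-[4-(benzyloxy)-3-methoxyphenyl]-6-{2-[4-(benzyloxy)-3-methoxyphenyl]ethyl}-4-hydroxy-5,6-dihydro-2H-pyran-3-carboxylate | COc1cc(CC[C@H]2CC(O)=C(C(=O)OC)[C@@H](c3ccc(OCc4ccccc4)c(OC)c3)O2)ccc1OCc1ccccc1
F5 | step 6 | (2S,4S,6S)-2-[4-(benzyloxy)-3-methoxyphenyl]-6-{2-[4-(benzyloxy)-3-methoxyphenyl]ethyl}tetrahydro-2H-pyran-4-ol | COc1cc(CC[C@H]2C[C@H](O)C[C@@H](c3ccc(OCc4ccccc4)c(OC)c3)O2)ccc1OCc1ccccc1
F6 | step 6 | (2S,4R,6S)-2-[4-(benzyloxy)-3-methoxyphenyl]-6-{2-[4-(benzyloxy)-3-methoxyphenyl]ethyl}tetrahydro-2H-pyran-4-yl 4-nitrobenzoate | COc1cc(CC[C@H]2C[C@@H](OC(=O)c3ccc(cc3)[N+](=O)[O-])C[C@@H](c3ccc(OCc4ccccc4)c(OC)c3)O2)ccc1OCc1ccccc1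
F0 | step 7 | none | none
A1 | alternative 1 | (1S)-1-[4-(benzyloxy)-3-methoxyphenyl]-2-{2-[(2S)-4-[4-(benzyloxy)-3-methoxyphenyl]-2-(tert-butyldimethylsilyloxy)butyl]-1,3-dithian-2-yl}ethan-1-ol | COc1cc(CC[C@H](O[Si](C)(C)C(C)(C)C)CC2(SCCCS2)C[C@@H](c3ccc(OCc4ccccc4)c(OC)c3)O)ccc1OCc1ccccc1
A2 | alternative 1 | tert-butyl(1,3-dithian-2-yl)dimethylsilane | CC(C)(C)[Si](C)(C)C1SCCCS1
A3 | alternative 1 | (2S)-2-{2-[4-(benzyloxy)-3-methoxyphenyl]ethyl}oxirane | COc1cc(CC[C@H]2CO2)ccc1OCc1ccccc1
A4 | alternative 1 | (2R)-2-[4-(benzyloxy)-3-methoxyphenyl]oxirane | C1[C@@H](c2ccc(OCc3ccccc3)c(OC)c2)O1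
A5 | alternative 2 | 4-[(2S,6R)-6-{2-[4-(benzyloxy)-3-methoxyphenyl]-2-hydroxyethyl}-4-methylidenetetrahydro-2H-pyran-2-yl]-2-methoxyphenyl 2,2-dimethylpropanoate (carbinol centre of the side chain undefined) | COc1cc(C(O)C[C@H]2CC(=C)C[C@@H](c3ccc(OC(=O)C(C)(C)C)c(OC)c3)O2)ccc1OCc1ccccc1
A6 | alternative 2 | 4-{(1S)-1-(ethenyloxy)-3-[(trimethylsilyl)methyl]but-3-en-1-yl}-2-methoxyphenyl 2,2-dimethylpropanoate | C=CO[C@@H](CC(=C)C[Si](C)(C)C)c1ccc(OC(=O)C(C)(C)C)c(OC)c1
A7 | alternative 3 | (2S)-2-[4-(benzyloxy)-3-methoxyphenyl]-6-{2-[4-(benzyloxy)-3-methoxyphenyl]ethyl}-2,3-dihydro-4H-pyran-4-one | COc1cc(CCC2=CC(=O)C[C@@H](c3ccc(OCc4ccccc4)c(OC)c3)O2)ccc1OCc1ccccc1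
A8 | alternative 3 | 6-[4-(benzyloxy)-3-methoxyphenyl]-2,4-bis(trimethylsilyloxy)hexa-1,3-diene (geometry at C3=C4 not defined) | C=C(O[Si](C)(C)C)C=C(CCc1ccc(OCc2ccccc2)c(OC)c1)O[Si](C)(C)C
A9 | alternative 3 | 6-[4-(benzyloxy)-3-methoxyphenyl]hexane-2,4-dione | CC(=O)CC(=O)CCc1ccc(OCc2ccccc2)c(OC)c1
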